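**Retrosynthetic overview**

- Ring C is formed last, by O1–C2 closure of a 1-(2,6-dioxygenated aryl)-3-arylpropynone, merged with unmasking of the 5-OH and 2'-OH groups.
- The ynone is cut at C3–C4 into an acyl anion equivalent (the carbene-derived Breslow intermediate of pentamethoxybenzaldehyde, ring A) and an alkynyl cation equivalent (a ring B alkynyl(phenyl)iodonium salt).
- The ring A aldehyde comes from 3,4,5-trimethoxybenzaldehyde by twofold ortho-bromination and CuBr-catalysed methoxylation; its mirror symmetry lets either ortho-oxygen become O1 and the other the 5-OH.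
- The ring B salt comes from 2-hydroxy-4,5-dimethoxybenzaldehyde by O-benzylation, one-carbon homologation to the alkyne and reaction with PhI(OH)OTs.
- Rings A and B are bought as benzenes; ring C is the only ring made.

Assumption: the target has no stereocentre or chiral axis (it is achiral), so no stereocontrol is needed and all SMILES carry no stereodescriptors; 2-hydroxy-4,5-dimethoxybenzaldehyde and PhI(OH)OTs are taken as catalogue chemicals.

**Step 1**
Reactants: 1 3,4,5-trimethoxybenzaldehyde
Product: 2 2,6-dibromo-3,4,5-trimethoxybenzaldehyde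
Conditions: Br2 (2.5 equiv), AcOH, 60 °C
Reagents that add atoms: bromine, BrBr
Why: Twofold electrophilic aromatic bromination at the only free ring positions, each activated by ortho- and para-methoxy groups; the slower second bromination is driven by excess Br2 and heat.

**Step 2**
Reactants: 2 2,6-dibromo-3,4,5-trimethoxybenzaldehyde
Product: 3 2,3,4,5,6-pentamethoxybenzaldehyde
Conditions: NaOMe (6 equiv), CuBr (20 mol%), MeOH/DMF, 110 °C, sealed vessel
Reagents that add atoms: sodium methoxide, [Na+].[O-]C
Why: Ullmann-type CuBr-catalysed methoxylation of aryl bromides, helped by the ortho-formyl group next to both C–Br bonds, as in the standard conversion of bromo-alkoxybenzaldehydes into their methoxy analogues.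

**Step 3**
Reactants: 4 2-hydroxy-4,5-dimethoxybenzaldehyde
Product: 6 1-(benzyloxy)-2-ethynyl-4,5-dimethoxybenzene, via 2-(benzyloxy)-4,5-dimethoxybenzaldehyde 5 (not isolated)
Conditions: BnBr (1.05 equiv), K2CO3 (3 equiv), MeCN, 60 °C; then MeOH, dimethyl (1-diazo-2-oxopropyl)phosphonate (1.3 equiv), 20 °C
Reagents that add atoms: benzyl bromide, BrCc1ccccc1; dimethyl (1-diazo-2-oxopropyl)phosphonate, CC(=O)C(=[N+]=[N-])P(=O)(OC)OC
Why: Williamson O-benzylation followed in the same K2CO3 suspension by Ohira–Bestmann (Seyferth–Gilbert) homologation of the aldehyde to the terminal alkyne.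

**Step 4**
Reactants: 6 1-(benzyloxy)-2-ethynyl-4,5-dimethoxybenzene
Product: 7 {[2-(benzyloxy)-4,5-dimethoxyphenyl]ethynyl}(phenyl)iodonium 4-methylbenzenesulfonate
Conditions: PhI(OH)OTs (1.0 equiv), CH2Cl2, 0 → 20 °C, dark; precipitation with Et2O
Reagents that add atoms: hydroxy(tosyloxy)iodobenzene, Cc1ccc(cc1)S(=O)(=O)OI(O)c1ccccc1
Why: Koser alkynyliodonium synthesis, in which the electrophilic trivalent-iodine reagent attacks the terminal carbon of the electron-rich arylalkyne and loss of the acetylenic proton and water leaves the alkynyl(phenyl)iodonium tosylate.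

**Step 5 (key step)**
Reactants: 3 2,3,4,5,6-pentamethoxybenzaldehyde; 7 {[2-(benzyloxy)-4,5-dimethoxyphenyl]ethynyl}(phenyl)iodonium 4-methylbenzenesulfonate
Product: 8 3-[2-(benzyloxy)-4,5-dimethoxyphenyl]-1-(2,3,4,5,6-pentamethoxyphenyl)prop-2-yn-1-one
Conditions: 2-(pentafluorophenyl)-6,7-dihydro-5H-pyrrolo[2,1-c][1,2,4]triazol-2-ium tetrafluoroborate (20 mol%), TMEDA (1.5 equiv), PhMe, −40 → −20 °C
Reagents that add atoms: none
Why: N-heterocyclic-carbene-catalysed C–H alkynylation of an aldehyde with an alkynyliodonium salt (Breslow-intermediate acyl anion catalysis, a Stetter-type polarity reversal): the carbene adds to the formyl group of 3, the resulting enaminol attacks the rod-shaped, sterically undemanding α-acetylenic carbon of 7 with loss of PhI, and collapse of the adduct releases the ynone and the carbene, while the two ortho-methoxy groups shut down self-benzoin so the acyl anion equivalent has only the iodonium salt to react with; no stereocentre is formed.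

**Step 6**
Reactants: 8 3-[2-(benzyloxy)-4,5-dimethoxyphenyl]-1-(2,3,4,5,6-pentamethoxyphenyl)prop-2-yn-1-one
Product: 10 Agehoustin F, via boron-chelated hydroxy-ynone 9 (not isolated)
Conditions: BCl3 (8 equiv), C6HMe5 (3 equiv), CH2Cl2, −78 → 20 °C, 6 h; then 1 M aq. HCl, THF, 40 °C
Reagents that add atoms: none
Why: Proposed new method: BCl3 removes the benzyl group (cation trapped by C6HMe5) and, through the six-membered carbonyl chelate, one ortho-methyl to give 9 as its O–BCl2 chelate; in this chelate the ynone is a strong vinylogous acceptor, so the remaining ortho-OMe oxygen closes 6-endo on the β-carbon and chloride takes the methyl from the resulting oxonium, giving the 5-O-boron chelate of the flavone, which acid hydrolysis frees (if cyclisation comes first, the new 5-OMe is cleaved by the usual peri-chelation, so both orders converge); closest known reactions are chelation-controlled ortho/peri O-demethylation of aryl ketones and 5-methoxyflavones by BCl3, BCl3-induced demethylative oxy-cyclisation of 2-alkynylanisoles, and ICl-induced demethylative 6-endo cyclisation of 2-methoxyaryl ynones.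

**Compound list**

1 | 3,4,5-trimethoxybenzaldehyde | COc1cc(C=O)cc(OC)c1OC | starting material
2 | 2,6-dibromo-3,4,5-trimethoxybenzaldehyde | O=Cc1c(Br)c(OC)c(OC)c(OC)c1Br | intermediate
3 | 2,3,4,5,6-pentamethoxybenzaldehyde | O=Cc1c(OC)c(OC)c(OC)c(OC)c1OC | intermediate
4 | 2-hydroxy-4,5-dimethoxybenzaldehyde | O=Cc1cc(OC)c(OC)cc1O | starting material
5 | 2-(benzyloxy)-4,5-dimethoxybenzaldehyde (not isolated) | O=Cc1cc(OC)c(OC)cc1OCc1ccccc1 | intermediate
6 | 1-(benzyloxy)-2-ethynyl-4,5-dimethoxybenzene | C#Cc1cc(OC)c(OC)cc1OCc1ccccc1 | intermediate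
7 | {[2-(benzyloxy)-4,5-dimethoxyphenyl]ethynyl}(phenyl)iodonium 4-methylbenzenesulfonate | COc1cc(C#C[I+]c2ccccc2)c(OCc2ccccc2)cc1OC.Cc1ccc(cc1)S(=O)(=O)[O-] | intermediate
8 | 3-[2-(benzyloxy)-4,5-dimethoxyphenyl]-1-(2,3,4,5,6-pentamethoxyphenyl)prop-2-yn-1-one | COc1cc(C#CC(=O)c2c(OC)c(OC)c(OC)c(OC)c2OC)c(OCc2ccccc2)cc1OC | intermediate
9 | 1-(2-hydroxy-3,4,5,6-tetramethoxyphenyl)-3-(2-hydroxy-4,5-dimethoxyphenyl)prop-2-yn-1-one (in the flask as its O–BCl2 chelates, not isolated) | COc1cc(O)c(C#CC(=O)c2c(O)c(OC)c(OC)c(OC)c2OC)cc1OC | intermediate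
10 | Agehoustin F, 5-hydroxy-2-(2-hydroxy-4,5-dimethoxyphenyl)-6,7,8-trimethoxy-4H-chromen-4-one (achiral) | COc1cc(O)c(-c2cc(=O)c3c(O)c(OC)c(OC)c(OC)c3o2)cc1OC | target

**Step count and risks**

Total step count: 6. Longest linear sequence: 4 steps (1 → 2 → 3 → 8 → 10; the ring B branch 4 → 6 → 7 → 8 → 10 is also 4).

Steps most likely to fail, with fallbacks:

Step 5. The aldehyde carries two ortho-methoxy groups, which slows carbene addition and Breslow-intermediate formation, and the iodonium salt is an electron-rich, less electrophilic one. The fallback keeps the same C3–C4 bond and the same nucleophilic-acyl logic in one-electron form, which is far less sensitive to ortho bulk. It sets out from alkyne 6 (with aldehyde 3 as partner) and comes back at ynone 8. Alkyne 6 is C-silylated (n-BuLi, Me3SiCl, THF, −78 °C) to {[2-(benzyloxy)-4,5-dimethoxyphenyl]ethynyl}trimethylsilane F1. Treatment of this with 1-hydroxy-1,2-benziodoxol-3(1H)-one and Me3SiOTf, then pyridine, gives the bench-stable 1-{[2-(benzyloxy)-4,5-dimethoxyphenyl]ethynyl}-1,2-benziodoxol-3(1H)-one F2. Heating 3 with this reagent and tert-butyl hydroperoxide in 1,2-dichloroethane at 80 °C abstracts the formyl hydrogen; the σ-type pentamethoxybenzoyl radical adds to the iodine-bearing alkyne carbon and expels the iodanyl radical, giving 8.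

Step 6. The cascade needs the second ortho-methoxy oxygen to cyclise inside the boron chelate; it may stop at 9, or excess BCl3 may start to attack the 6-OMe. The fallback runs the three events separately, setting out from 8 and coming back at 10. BCl3/C6HMe5 at −78 → 0 °C with a methanol quench gives 9, this time isolated. K2CO3 in MeOH at 20 °C then closes the free 2-hydroxyl onto the ynone by ordinary 6-endo oxa-Michael addition, giving 2-(2-hydroxy-4,5-dimethoxyphenyl)-5,6,7,8-tetramethoxy-4H-chromen-4-one F3. BCl3 (2 equiv) in CH2Cl2 at 0 °C then cleaves only the 5-OMe peri to the carbonyl, giving 10.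

Step 4. The very electron-rich arylalkyne can add tosylate or be oxidised on the ring by PhI(OH)OTs, and the salt may be unstable. The fallback replaces C–H attack by ipso-substitution at a C–B bond, setting out from 6 and coming back at 7. Alkyne 6 is converted (n-BuLi; 2-isopropoxy-4,4,5,5-tetramethyl-1,3,2-dioxaborolane; HCl in Et2O) into 2-{[2-(benzyloxy)-4,5-dimethoxyphenyl]ethynyl}-4,4,5,5-tetramethyl-1,3,2-dioxaborolane F4. Boron-to-iodine alkynyl transfer with PhI(OH)OTs in CH2Cl2 at 0 °C then gives 7 without a vinyl cation intermediate.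

**Further compounds**

F1 | step 5 | {[2-(benzyloxy)-4,5-dimethoxyphenyl]ethynyl}trimethylsilane | C[Si](C)(C)C#Cc1cc(OC)c(OC)cc1OCc1ccccc1
F2 | step 5 | 1-{[2-(benzyloxy)-4,5-dimethoxyphenyl]ethynyl}-1,2-benziodoxol-3(1H)-one | O=C1OI(C#Cc2cc(OC)c(OC)cc2OCc2ccccc2)c2ccccc12
F3 | step 6 | 2-(2-hydroxy-4,5-dimethoxyphenyl)-5,6,7,8-tetramethoxy-4H-chromen-4-one | COc1cc(O)c(-c2cc(=O)c3c(OC)c(OC)c(OC)c(OC)c3o2)cc1OC
F4 | step 4 | 2-{[2-(benzyloxy)-4,5-dimethoxyphenyl]ethynyl}-4,4,5,5-tetramethyl-1,3,2-dioxaborolane | CC1(C)OB(C#Cc2cc(OC)c(OC)cc2OCc2ccccc2)OC1(C)C
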